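**Direct plan and its weak points**

A direct plan would build the acyclic enyne A1, which carries a siloxy-vinylcyclopropane, from D-valine, would close both rings at once by a rhodium-catalysed [5+2] cycloaddition to hexahydroazulene A2, and would then adjust the oxidation pattern through diosphenol A3.
- The assembly of A1 would be weak: about fifteen linear steps (self-regeneration of one stereocentre, then four chain and alkyne homologations) are spent on a precursor that holds one tertiary carbinol and two π-systems.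
- The double ring closure to A2 would be weak: the quaternary C8a must form at a trisubstituted alkene terminus, with its face chosen only by a 1,3-relay from a carbinol whose two substituents (OSiEt3, isopropyl) differ little in size.
- The oxidation-level adjustment after the cycloaddition would be weak: a hydroboration that also reduces the C7 ketone, a diol-to-diketone oxidation, the diosphenol A3, a reduction and a late palladium dehydrogenation beside a free ketol and an allylic ester, about nine steps that form no C–C bond.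

**Retrosynthetic overview of the new route**

- Key disconnection: the C8–C8a bond of the seven-membered ring (C3a–C4–C5–C6–C7–C8–C8a). Its C6-methyl enone next to the quaternary ring-fusion carbon C8a is the retron of a divinylcyclopropane–cycloheptadiene rearrangement; a cyclopropane bond C4–C6 that is absent from the target would be made on purpose and broken in the key step (strain release).
- Ring order: the five-membered ring would be bought (2-bromo-3-methylcyclopent-2-en-1-one, C3 masked as a ketal) and joined to a C5 alkenyl iodide from (S)-but-3-yn-2-ol; the seven-membered ring would close second, and five steps would lead to the key-step precursor.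
- Stereocontrol: one purchased stereocentre would direct the cyclopropanation and then be oxidised away; the cyclopropane would transfer its chirality to C8a, and the angular methyl would relay to C4, C3a, C3 and C8 on the rigid bicycle.
- The rearrangement would deliver the C6=C7 enol silane (direct enone formation) and, after ketal removal, the C3a=C4 enone (conjugate borylation sets C4–O and C3a–H), so the long run-up, the weak relay and the redox shuffle of the direct plan would not arise.

Key step: step 6

Remark: locants C1–C8a are those of the azulene numbering of the target and are used for the same carbons in all intermediates; the β face is the face of the C8a methyl group.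

**Route**

Step 1
Reactants: 1 (S)-but-3-yn-2-ol
Product: 3 (2S,3Z)-4-iodo-3-methylbut-3-en-2-ol, via alkenylmagnesium chelate 2 (not isolated)
Conditions: MeMgBr (3 equiv), CuI (10 mol%), THF, −10 °C → rt; then I2, −78 → 0 °C
Reagents that add atoms: methylmagnesium bromide, C[Mg]Br; iodine, II
Why: Copper-catalysed anti-carbomagnesiation of a propargylic alcohol, in which the magnesium alkoxide directs methyl to the internal carbon and magnesium to the terminal carbon cis to the carbinol, and iodinolysis with retention should give the Z alkenyl iodide without touching the carbinol stereocentre.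

Step 2
Reactants: 4 2-bromo-3-methylcyclopent-2-en-1-one
Product: 5 6-bromo-7-methyl-1,4-dioxaspiro[4.4]non-6-ene
Conditions: ethane-1,2-diol, TsOH·H2O (cat.), benzene, reflux, Dean–Stark
Reagents that add atoms: ethane-1,2-diol, OCCO
Why: Acid-catalysed ketalisation masks the C3 ketone and turns the bromoenone into a precursor of an α-ketovinyl anion equivalent.

Step 3
Reactants: 5 6-bromo-7-methyl-1,4-dioxaspiro[4.4]non-6-ene; 3 (2S,3Z)-4-iodo-3-methylbut-3-en-2-ol
Product: 8 (2S,3Z)-3-methyl-4-(7-methyl-1,4-dioxaspiro[4.4]non-6-en-6-yl)but-3-en-2-ol, via alkenyllithium 6 (not isolated), via lithium triisopropyl borate 7 (not isolated)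
Conditions: 5, nBuLi, THF, −78 °C; B(OiPr)3, −78 °C → rt; then 3, Pd(OAc)2 (3 mol%), SPhos (6 mol%), K3PO4 (aq), THF, 40 °C
Reagents that add atoms: none
Why: Bromine–lithium exchange and borylation give an alkenyl borate that should undergo Suzuki–Miyaura coupling with the alkenyl iodide with retention of the Z geometry, the free alcohol being tolerated.

Step 4
Reactants: 8 (2S,3Z)-3-methyl-4-(7-methyl-1,4-dioxaspiro[4.4]non-6-en-6-yl)but-3-en-2-ol
Product: 9 (1S)-1-[(1S,2R)-1-methyl-2-(7-methyl-1,4-dioxaspiro[4.4]non-6-en-6-yl)cyclopropyl]ethan-1-ol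
Conditions: Et2Zn (2.2 equiv), CH2I2 (4.4 equiv), CH2Cl2, −10 → 0 °C
Reagents that add atoms: diiodomethane, ICI
Why: Hydroxyl-directed Simmons–Smith (Furukawa) cyclopropanation is stereospecific (Z alkene gives the cis cyclopropane) and, with the carbinol hydrogen eclipsing the alkene to avoid allylic 1,3-strain with the cis cyclopentenyl group, should deliver CH2 from the hydroxyl face, so the purchased carbinol sets both ring stereocentres while the undirected tetrasubstituted ring alkene stays untouched.

Step 5
Reactants: 9 (1S)-1-[(1S,2R)-1-methyl-2-(7-methyl-1,4-dioxaspiro[4.4]non-6-en-6-yl)cyclopropyl]ethan-1-ol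
Product: 10 1-[(1S,2R)-1-methyl-2-(7-methyl-1,4-dioxaspiro[4.4]non-6-en-6-yl)cyclopropyl]ethan-1-one
Conditions: Dess–Martin periodinane, NaHCO3, CH2Cl2, 0 °C → rt
Reagents that add atoms: none
Why: Buffered Dess–Martin oxidation gives the cyclopropyl methyl ketone (C7) and removes the directing stereocentre once it has done its work, without acid that could open the ketal or the cyclopropane.

Step 6
Reactants: 10 1-[(1S,2R)-1-methyl-2-(7-methyl-1,4-dioxaspiro[4.4]non-6-en-6-yl)cyclopropyl]ethan-1-one
Product: 13 tert-butyl{[(8a'R)-6',8a'-dimethyl-1',2',8',8a'-tetrahydro-5'H-spiro[[1,3]dioxolane-2,3'-azulen]-7'-yl]oxy}dimethylsilane, via potassium enolate 11 (not isolated), via silyl enol ether 12 (not isolated)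
Conditions: KN(SiMe3)2 (1.1 equiv), tBuMe2SiCl (1.2 equiv), THF, −78 °C → rt; then toluene, 90 °C
Reagents that add atoms: tert-butyldimethylsilyl chloride, CC(C)(C)[Si](C)(C)Cl
Why: The kinetic potassium enolate of the methyl ketone is silylated on oxygen, and the resulting cis-1-(1-siloxyvinyl)-2-alkenylcyclopropane should undergo the [3,3] sigmatropic divinylcyclopropane–cycloheptadiene (Cope) rearrangement through the boat transition state, driven by release of cyclopropane strain. The closest known reaction type is the thermal rearrangement of silyl enol ethers of cis-2-alkenylcyclopropyl ketones to 1-siloxycyclohepta-1,4-dienes, including cycloalkenyl partners that give ring-fusion quaternary carbons. The seven-membered ring closes by suprafacial bond formation between the enol ether CH2 (C8) and the methyl-bearing alkene carbon (C8a) while the cyclopropane bond C4–C6, which is not in the target, breaks; the five-membered ring is already present. The only new stereocentre, C8a, is controlled by the cyclopropane: in the boat, C8 can reach C8a only on the cyclopentene face that carries C6, so the (1S,2R) cyclopropane should give 8aR by chirality transfer. The step needs the rearrangement to outrun cyclopropane stereomutation, retro-Claisen opening and homodienyl hydrogen shifts; the cis geometry fixed by the stereospecific cyclopropanation, the electron-rich siloxy diene and the absence of a cis C–H donor are meant to secure this, and the one penalty, the methyl group that must point inward in the boat, is met by heating. The product carries the C6=C7 enol silane and the masked C3 enone exactly where the later steps need them.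

Step 7
Reactants: 13 tert-butyl{[(8a'R)-6',8a'-dimethyl-1',2',8',8a'-tetrahydro-5'H-spiro[[1,3]dioxolane-2,3'-azulen]-7'-yl]oxy}dimethylsilane
Product: 14 (8aR)-7-[(tert-butyldimethylsilyl)oxy]-6,8a-dimethyl-1,2,8,8a-tetrahydroazulen-3(5H)-one
Conditions: PPTS (0.1 equiv), acetone–H2O (20:1), 0 °C → rt
Reagents that add atoms: water, O
Why: Acid-catalysed hydrolysis of the allylic (2-alkylidene) dioxolane, which ionises far more readily than a saturated ketal, should unmask the C3 ketone as the C3a=C4 conjugated enone, while the hindered tetrasubstituted silyl enol ether should survive the weakly acidic medium.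

Step 8
Reactants: 14 (8aR)-7-[(tert-butyldimethylsilyl)oxy]-6,8a-dimethyl-1,2,8,8a-tetrahydroazulen-3(5H)-one
Product: 16 (3aS,4S,8aR)-7-[(tert-butyldimethylsilyl)oxy]-4-hydroxy-6,8a-dimethyl-2,3a,4,5,8,8a-hexahydroazulen-3(1H)-one, via boryl ketone 15 (not isolated)
Conditions: CuCl (5 mol%), Xantphos (5 mol%), NaOtBu (10 mol%), B2pin2 (1.2 equiv), MeOH (2 equiv), THF, rt; then NaBO3·4H2O, THF–H2O, 0 °C → rt
Reagents that add atoms: sodium perborate, B(=O)O[O-].[Na+]
Why: Copper-catalysed conjugate borylation of the enone and oxidation of the C–B bond with retention: boron should add to C4 and the enolate should be protonated at C3a on the face opposite the angular C8a methyl (the course known for additions to steroidal 5-enes), giving the 4α-hydroxyl and the trans ring fusion, while the enol silane is inert.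

Step 9
Reactants: 16 (3aS,4S,8aR)-7-[(tert-butyldimethylsilyl)oxy]-4-hydroxy-6,8a-dimethyl-2,3a,4,5,8,8a-hexahydroazulen-3(1H)-one
Product: 17 (3R,3aS,4S,8aR)-7-[(tert-butyldimethylsilyl)oxy]-6,8a-dimethyl-3-(propan-2-yl)-1,2,3,3a,4,5,8,8a-octahydroazulene-3,4-diol
Conditions: CeCl3 (3.5 equiv), iPrMgCl (3.2 equiv), THF, −78 °C; then 16, −78 → −30 °C
Reagents that add atoms: isopropylmagnesium chloride, CC(C)[Mg]Cl
Why: Organocerium 1,2-addition, in which the weakly basic reagent should add to the C3 ketone without enolisation or retro-aldol cleavage and from the face opposite the 1,3-syn-axial angular methyl (the course known for 4-oxo-5α-steroids), so the new hydroxyl ends cis to that methyl (3R); C7 stays protected as its enol silane.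

Step 10
Reactants: 17 (3R,3aS,4S,8aR)-7-[(tert-butyldimethylsilyl)oxy]-6,8a-dimethyl-3-(propan-2-yl)-1,2,3,3a,4,5,8,8a-octahydroazulene-3,4-diol; 18 4-methoxybenzoyl chloride
Product: 19 (3R,3aS,4S,8aR)-7-[(tert-butyldimethylsilyl)oxy]-3-hydroxy-6,8a-dimethyl-3-(propan-2-yl)-1,2,3,3a,4,5,8,8a-octahydroazulen-4-yl 4-methoxybenzoate
Conditions: 18 (1.3 equiv), pyridine, DMAP (cat.), CH2Cl2, 0 °C → rt
Reagents that add atoms: none
Why: Nucleophile-catalysed acylation should take place only at the secondary C4 alcohol, because the tertiary C3 alcohol and the enol silane do not react under these conditions.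

Step 11
Reactants: 19 (3R,3aS,4S,8aR)-7-[(tert-butyldimethylsilyl)oxy]-3-hydroxy-6,8a-dimethyl-3-(propan-2-yl)-1,2,3,3a,4,5,8,8a-octahydroazulen-4-yl 4-methoxybenzoate
Product: 20 (3R,3aS,4S,8aR)-3-hydroxy-6,8a-dimethyl-7-oxo-3-(propan-2-yl)-1,2,3,3a,4,7,8,8a-octahydroazulen-4-yl 4-methoxybenzoate
Conditions: Pd(OAc)2 (1.2 equiv), MeCN–CH2Cl2, rt → 40 °C
Reagents that add atoms: none
Why: Saegusa–Ito oxidation of the regiodefined enol silane delivered by the rearrangement: palladation at C6 and β-hydride elimination towards C5 should give the C5=C6 enone, with stoichiometric palladium diacetate and no phosphine so that the allylic ester is not ionised; no stereocentre is touched.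

Step 12
Reactants: 20 (3R,3aS,4S,8aR)-3-hydroxy-6,8a-dimethyl-7-oxo-3-(propan-2-yl)-1,2,3,3a,4,7,8,8a-octahydroazulen-4-yl 4-methoxybenzoate
Product: 23 (3R,3aS,4S,8S,8aS)-3,8-dihydroxy-6,8a-dimethyl-7-oxo-3-(propan-2-yl)-1,2,3,3a,4,7,8,8a-octahydroazulen-4-yl 4-methoxybenzoate, via silyl dienol ether 21 (not isolated), via silyloxy epoxide 22 (not isolated)
Conditions: LiN(SiMe3)2 (3 equiv), Me3SiCl (4 equiv), THF, −78 → −40 °C; then dimethyldioxirane, acetone–CH2Cl2, −40 °C; then aq. citric acid, THF, rt
Reagents that add atoms: dimethyldioxirane, CC1(C)OO1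
Why: Rubottom oxidation at the only enolisable α-position: internal-quench silylation gives the cross-conjugated silyl dienol ether and caps the tertiary alkoxide at once (no acyl migration), the dioxirane should epoxidise the electron-rich C7=C8 bond on the face away from the angular methyl, and acidic work-up gives the axial 8-hydroxy ketone (8S, the kinetic epimer) and frees the C3 alcohol.

Step 13
Reactants: 23 (3R,3aS,4S,8S,8aS)-3,8-dihydroxy-6,8a-dimethyl-7-oxo-3-(propan-2-yl)-1,2,3,3a,4,7,8,8a-octahydroazulen-4-yl 4-methoxybenzoate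
Product: 25 (3R,3aS,4S,8R,8aS)-3,8-dihydroxy-6,8a-dimethyl-7-oxo-3-(propan-2-yl)-1,2,3,3a,4,7,8,8a-octahydroazulen-4-yl 4-methoxybenzoate, via enediol 24 (not isolated)
Conditions: DBU (0.2 equiv), toluene, rt
Reagents that add atoms: none
Why: Base-mediated epimerisation of the α-ketol through its enediol under thermodynamic control: the equatorial C8 hydroxyl cis to the angular methyl and hydrogen-bonded to the C7 carbonyl should be the stable epimer (as in 12-hydroxy-11-oxo steroids), and the C7 ketone is retained because the isomeric C8 ketone would lose conjugation.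

**Compound list**

1 | (S)-but-3-yn-2-ol | C[C@H](O)C#C | starting material
2 | (5S)-4,5-dimethyl-2,5-dihydro-1,2-oxamagnesole (alkenylmagnesium alkoxide chelate, not isolated) | C[C@@H]1O[Mg]C=C1C | intermediate
3 | (2S,3Z)-4-iodo-3-methylbut-3-en-2-ol | C[C@H](O)/C(C)=C\I | intermediate
4 | 2-bromo-3-methylcyclopent-2-en-1-one | CC1=C(Br)C(=O)CC1 | starting material
5 | 6-bromo-7-methyl-1,4-dioxaspiro[4.4]non-6-ene | CC1=C(Br)C2(CC1)OCCO2 | intermediate
6 | (7-methyl-1,4-dioxaspiro[4.4]non-6-en-6-yl)lithium (not isolated) | [Li]C1=C(C)CCC12OCCO2 | intermediate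
7 | lithium triisopropoxy(7-methyl-1,4-dioxaspiro[4.4]non-6-en-6-yl)borate (not isolated) | [Li+].CC(C)O[B-](OC(C)C)(OC(C)C)C1=C(C)CCC12OCCO2 | intermediate
8 | (2S,3Z)-3-methyl-4-(7-methyl-1,4-dioxaspiro[4.4]non-6-en-6-yl)but-3-en-2-ol | C[C@H](O)/C(C)=C\C1=C(C)CCC12OCCO2 | intermediate
9 | (1S)-1-[(1S,2R)-1-methyl-2-(7-methyl-1,4-dioxaspiro[4.4]non-6-en-6-yl)cyclopropyl]ethan-1-ol (carbinol and cyclopentenyl group cis on the cyclopropane) | C[C@H](O)[C@@]1(C)C[C@H]1C2=C(C)CCC23OCCO3 | intermediate
10 | 1-[(1S,2R)-1-methyl-2-(7-methyl-1,4-dioxaspiro[4.4]non-6-en-6-yl)cyclopropyl]ethan-1-one | CC(=O)[C@@]1(C)C[C@H]1C2=C(C)CCC23OCCO3 | intermediate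
11 | potassium enolate of 10 (not isolated) | [K+].[O-]C(=C)[C@@]1(C)C[C@H]1C2=C(C)CCC23OCCO3 | intermediate
12 | tert-butyl(dimethyl)({1-[(1S,2R)-1-methyl-2-(7-methyl-1,4-dioxaspiro[4.4]non-6-en-6-yl)cyclopropyl]ethenyl}oxy)silane (key-step precursor, not isolated) | C=C(O[Si](C)(C)C(C)(C)C)[C@@]1(C)C[C@H]1C2=C(C)CCC23OCCO3 | intermediate
13 | tert-butyl{[(8a'R)-6',8a'-dimethyl-1',2',8',8a'-tetrahydro-5'H-spiro[[1,3]dioxolane-2,3'-azulen]-7'-yl]oxy}dimethylsilane (ethylene ketal of 14) | CC1=C(O[Si](C)(C)C(C)(C)C)C[C@@]2(C)CCC3(OCCO3)C2=CC1 | intermediate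
14 | (8aR)-7-[(tert-butyldimethylsilyl)oxy]-6,8a-dimethyl-1,2,8,8a-tetrahydroazulen-3(5H)-one | CC1=C(O[Si](C)(C)C(C)(C)C)C[C@@]2(C)CCC(=O)C2=CC1 | intermediate
15 | (3aR,4S,8aR)-7-[(tert-butyldimethylsilyl)oxy]-6,8a-dimethyl-4-(4,4,5,5-tetramethyl-1,3,2-dioxaborolan-2-yl)-2,3a,4,5,8,8a-hexahydroazulen-3(1H)-one (not isolated) | CC1(C)OB(OC1(C)C)[C@H]2CC(C)=C(O[Si](C)(C)C(C)(C)C)C[C@@]3(C)CCC(=O)[C@H]23 | intermediate
16 | (3aS,4S,8aR)-7-[(tert-butyldimethylsilyl)oxy]-4-hydroxy-6,8a-dimethyl-2,3a,4,5,8,8a-hexahydroazulen-3(1H)-one (trans-fused; C4–OH and C3a–H opposite the angular methyl) | O[C@H]2CC(C)=C(O[Si](C)(C)C(C)(C)C)C[C@@]3(C)CCC(=O)[C@H]23 | intermediate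
17 | (3R,3aS,4S,8aR)-7-[(tert-butyldimethylsilyl)oxy]-6,8a-dimethyl-3-(propan-2-yl)-1,2,3,3a,4,5,8,8a-octahydroazulene-3,4-diol | O[C@H]2CC(C)=C(O[Si](C)(C)C(C)(C)C)C[C@@]3(C)CC[C@@](O)(C(C)C)[C@H]23 | intermediate
18 | 4-methoxybenzoyl chloride | COc1ccc(cc1)C(Cl)=O | starting material
19 | (3R,3aS,4S,8aR)-7-[(tert-butyldimethylsilyl)oxy]-3-hydroxy-6,8a-dimethyl-3-(propan-2-yl)-1,2,3,3a,4,5,8,8a-octahydroazulen-4-yl 4-methoxybenzoate | COc1ccc(cc1)C(=O)O[C@H]2CC(C)=C(O[Si](C)(C)C(C)(C)C)C[C@@]3(C)CC[C@@](O)(C(C)C)[C@H]23 | intermediate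
20 | (3R,3aS,4S,8aR)-3-hydroxy-6,8a-dimethyl-7-oxo-3-(propan-2-yl)-1,2,3,3a,4,7,8,8a-octahydroazulen-4-yl 4-methoxybenzoate | COc1ccc(cc1)C(=O)O[C@H]2C=C(C)C(=O)C[C@@]3(C)CC[C@@](O)(C(C)C)[C@H]23 | intermediate
21 | bis(trimethylsilyl) derivative of 20: C3 trimethylsilyl ether and cross-conjugated C7(OSiMe3)=C8 dienol ether (not isolated) | COc1ccc(cc1)C(=O)O[C@H]2C=C(C)C(O[Si](C)(C)C)=C[C@@]3(C)CC[C@@](O[Si](C)(C)C)(C(C)C)[C@H]23 | intermediate
22 | C7–C8 epoxide of 21 with the epoxide oxygen on the face opposite the C8a methyl (not isolated) | COc1ccc(cc1)C(=O)O[C@H]2C=C(C)[C@@]4(O[Si](C)(C)C)O[C@H]4[C@@]3(C)CC[C@@](O[Si](C)(C)C)(C(C)C)[C@H]23 | intermediate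
23 | (3R,3aS,4S,8S,8aS)-3,8-dihydroxy-6,8a-dimethyl-7-oxo-3-(propan-2-yl)-1,2,3,3a,4,7,8,8a-octahydroazulen-4-yl 4-methoxybenzoate (8-epimer of the target) | COc1ccc(cc1)C(=O)O[C@H]2C=C(C)C(=O)[C@@H](O)[C@@]3(C)CC[C@@](O)(C(C)C)[C@H]23 | intermediate
24 | (3R,3aS,4S,8aS)-3,7,8-trihydroxy-6,8a-dimethyl-3-(propan-2-yl)-1,2,3,3a,4,8a-hexahydroazulen-4-yl 4-methoxybenzoate (enediol, not isolated) | COc1ccc(cc1)C(=O)O[C@H]2C=C(C)C(O)=C(O)[C@@]3(C)CC[C@@](O)(C(C)C)[C@H]23 | intermediate
25 | (3R,3aS,4S,8R,8aS)-3,8-dihydroxy-6,8a-dimethyl-7-oxo-3-(propan-2-yl)-1,2,3,3a,4,7,8,8a-octahydroazulen-4-yl 4-methoxybenzoate | COc1ccc(C(=O)O[C@H]2C=C(C)C(=O)[C@H](O)[C@@]3(C)CC[C@@](O)(C(C)C)[C@H]23)cc1 | target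

**Step count and risks**

Total step count: 13. Longest linear sequence: 12 steps (steps 1 and 3–13 from compound 1; equally steps 2–13 from compound 4).

The three steps most likely to fail:

- Step 6 (key rearrangement). The methyl group that must point inward in the boat may slow the sigmatropic shift enough for stereomutation of the cyclopropane to the unreactive trans isomer or loss of the enol silane to take over. The fallback would set out from ketone 10 and replace the pericyclic shift by a stepwise polar sequence. Ketal hydrolysis (PPTS, wet acetone) would give 2-[(1R,2S)-2-acetyl-2-methylcyclopropyl]-3-methylcyclopent-2-en-1-one F1. KN(SiMe3)2 in THF would then bring about an intramolecular Michael addition of the methyl ketone enolate to the β-carbon (C8a) of the cyclopentenone, giving the potassium enolate of the tricyclic Michael adduct F2. The enolate of F2 would open the acyl cyclopropane by retro-Michael fragmentation of the C4–C6 bond, and trapping of the resulting C7 enolate with tBuMe2SiCl would return to the route at enone 14.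

- Step 13 (equilibration at C8). The thermodynamic bias may be too small, or γ-deprotonation may start to epimerise C4 before C8 has equilibrated. The fallback would set out from the 8-epimer 23 and use kinetic hydride delivery. Dess–Martin oxidation would give (3R,3aS,4S,8aS)-3-hydroxy-6,8a-dimethyl-7,8-dioxo-3-(propan-2-yl)-1,2,3,3a,4,7,8,8a-octahydroazulen-4-yl 4-methoxybenzoate F3, which cannot enolise. NaBH4 in CH2Cl2–MeOH at −78 °C should then reduce the non-conjugated C8 carbonyl from the face opposite the angular methyl and return to the route at the target 25.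

- Step 9 (isopropyl addition). The hindered ketone may be enolised (with β-elimination of the C4 oxygen) or reduced by β-hydride transfer instead of undergoing addition. The fallback would set out from hydroxy ketone 16. Addition of 2-propenylmagnesium bromide with CeCl3, an sp2 nucleophile without β-hydrogen, would give (3S,3aS,4S,8aR)-7-[(tert-butyldimethylsilyl)oxy]-6,8a-dimethyl-3-(prop-1-en-2-yl)-1,2,3,3a,4,5,8,8a-octahydroazulene-3,4-diol F4. Hydrogenation of its 1,1-disubstituted alkene with RhCl(PPh3)3 and H2 in benzene, which should leave the tetrasubstituted enol silane alone, would return to the route at diol 17.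

Further compounds
F1 | step 6 | 2-[(1R,2S)-2-acetyl-2-methylcyclopropyl]-3-methylcyclopent-2-en-1-one | CC(=O)[C@@]1(C)C[C@H]1C2=C(C)CCC2=O
F2 | step 6 | potassium enolate of the tricyclic Michael adduct (C8–C8a bond formed, cyclopropane C4–C5–C6 intact, enolate at C3=C3a) | [K+].[O-]C1=C2[C@@H]3C[C@]3(C)C(=O)C[C@@]2(C)CC1
F3 | step 13 | (3R,3aS,4S,8aS)-3-hydroxy-6,8a-dimethyl-7,8-dioxo-3-(propan-2-yl)-1,2,3,3a,4,7,8,8a-octahydroazulen-4-yl 4-methoxybenzoate | COc1ccc(cc1)C(=O)O[C@H]2C=C(C)C(=O)C(=O)[C@@]3(C)CC[C@@](O)(C(C)C)[C@H]23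
F4 | step 9 | (3S,3aS,4S,8aR)-7-[(tert-butyldimethylsilyl)oxy]-6,8a-dimethyl-3-(prop-1-en-2-yl)-1,2,3,3a,4,5,8,8a-octahydroazulene-3,4-diol | O[C@H]2CC(C)=C(O[Si](C)(C)C(C)(C)C)C[C@@]3(C)CC[C@@](O)(C(C)=C)[C@H]23
A1 | direct plan | tert-butyl(dimethyl)({1-[(1E,5R)-2-methyl-5-(propan-2-yl)-5-[(triethylsilyl)oxy]hept-1-en-6-yn-1-yl]cyclopropyl}oxy)silane | C#C[C@](O[Si](CC)(CC)CC)(C(C)C)CC/C(C)=C/C1(O[Si](C)(C)C(C)(C)C)CC1
A2 | direct plan | (3R,8aR)-7-[(tert-butyldimethylsilyl)oxy]-8a-methyl-3-(propan-2-yl)-3-[(triethylsilyl)oxy]-1,2,3,5,6,8a-hexahydroazulene | C1=C2[C@](O[Si](CC)(CC)CC)(C(C)C)CC[C@]2(C)C=C(O[Si](C)(C)C(C)(C)C)CC1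
A3 | direct plan | (3R,3aS,4S,8aS)-3,7-dihydroxy-6,8a-dimethyl-8-oxo-3-(propan-2-yl)-1,2,3,3a,4,5,8,8a-octahydroazulen-4-yl 4-methoxybenzoate | COc1ccc(cc1)C(=O)O[C@H]2CC(C)=C(O)C(=O)[C@@]3(C)CC[C@@](O)(C(C)C)[C@H]23
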